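Target: 2,5-dihydroxy-3-[(E)-nonadec-14-enyl]-1,4-benzoquinone, side chain numbered C1' (ring-bound) to C19'. Enabling feature: the only functional group of the chain, the E alkene C14'=C15', follows thirteen unbranched methylenes, so C13' can be a primary radical released from a carboxylic acid and C14'–C19' an intact (E)-hex-1-enyl unit.
Retrosynthesis: the two ring O–H go back to O–Me vinylogous esters and the quinone to a 1,2,4,5-tetramethoxybenzene; the chain is cut at C13'–C14' into a redox-active ester and (E)-1-iodohex-1-ene; the acid is cut at C12'–C13' (malonate) and at aryl–C1' (aryllithium plus 1,12-dibromododecane).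
Forward: the six-membered carbocycle is bought as the arene and no ring is formed; the chain grows aryl–C1' (step 1), C12'–C13' (step 2) and C13'–C14' by nickel-electrocatalytic decarboxylative alkenylation (step 6); the ring is then oxidised and unmasked (steps 7 and 8).
Stereochemistry: there is no stereocentre; the E geometry comes from syn hydrozirconation of hex-1-yne with retentive iodinolysis (step 5) and passes unchanged through the stereoretentive coupling.

Key step: step 6

Remark: the target is drawn as one of two degenerate hydroxyquinone tautomers, which are one compound; compounds 1, 2, 5, 10 and 12 are taken as commercial.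

Step 1
Reactants: 1 1,2,4,5-tetramethoxybenzene; 2 1,12-dibromododecane
Product: 4 3-(12-bromododecyl)-1,2,4,5-tetramethoxybenzene, via aryllithium 3 (not isolated)
Conditions: n-BuLi, THF, 0 °C to rt; then 2 (3 equiv), HMPA, −40 °C to rt
Reagents that add atoms: none
Why: Directed ortho-lithiation removes the ring hydrogen flanked by two methoxy groups, and the aryllithium displaces one bromide of the excess dibromide in an HMPA-promoted SN2 alkylation, the excess suppressing double arylation.

Step 2
Reactants: 4 3-(12-bromododecyl)-1,2,4,5-tetramethoxybenzene; 5 diethyl malonate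
Product: 7 diethyl 2-[12-(2,3,5,6-tetramethoxyphenyl)dodecyl]propanedioate, via sodium malonate enolate 6 (not isolated)
Conditions: 5 (3 equiv), NaH, THF/DMF, 0 °C; then 4, NaI (cat.), 60 °C
Reagents that add atoms: none
Why: In this malonic ester synthesis the soft sodium enolate, used in excess to avoid dialkylation, displaces the primary bromide (assisted by in situ Finkelstein exchange) and so adds C13' together with the future carboxyl carbon.

Step 3
Reactants: 7 diethyl 2-[12-(2,3,5,6-tetramethoxyphenyl)dodecyl]propanedioate
Product: 9 14-(2,3,5,6-tetramethoxyphenyl)tetradecanoic acid, via malonic diacid 8 (not isolated)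
Conditions: KOH, EtOH/H2O, reflux; aq. HCl; then neat, 150 °C
Reagents that add atoms: potassium hydroxide, [K+].[OH-]
Why: Saponification followed by thermal decarboxylation of the malonic acid through its six-membered cyclic transition state is the standard close of a malonic ester synthesis, and the tetramethoxyarene is inert to base, dilute acid and heat.

Step 4
Reactants: 9 14-(2,3,5,6-tetramethoxyphenyl)tetradecanoic acid; 10 N-hydroxyphthalimide
Product: 11 1,3-dioxoisoindolin-2-yl 14-(2,3,5,6-tetramethoxyphenyl)tetradecanoate
Conditions: N,N'-diisopropylcarbodiimide, DMAP (cat.), CH2Cl2, rt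
Reagents that add atoms: none
Why: In this Steglich-type carbodiimide esterification the carbodiimide-activated acid is intercepted by the N-hydroxy group under neutral conditions to give the redox-active ester, with no other nucleophilic or acidic site in the molecule.

Step 5
Reactants: 12 hex-1-yne
Product: 14 (E)-1-iodohex-1-ene, via alkenylzirconocene chloride 13 (not isolated)
Conditions: Cp2Zr(H)Cl, THF, rt; then I2, 0 °C
Reagents that add atoms: iodine, II
Why: Hydrozirconation adds Zr–H syn and with the metal at the terminal carbon of the alkyne, and iodinolysis of the carbon–zirconium bond proceeds with retention, so the E iodide should form as a single geometric isomer.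

Step 6
Reactants: 11 1,3-dioxoisoindolin-2-yl 14-(2,3,5,6-tetramethoxyphenyl)tetradecanoate; 14 (E)-1-iodohex-1-ene
Product: 15 1,2,4,5-tetramethoxy-3-[(E)-nonadec-14-enyl]benzene
Conditions: 14 (2 equiv), NiCl2·6H2O (10 mol %), 2,2'-bipyridine (10 mol %), AgNO3 (0.3 equiv), DMF, Mg anode, reticulated vitreous carbon cathode, undivided cell, constant current, rt
Reagents that add atoms: none
Why: Cathodically generated low-valent nickel–bipyridine inserts into the carbon–iodine bond of 14 with retention of the E geometry, while single-electron transfer to the N-acyloxyphthalimide of 11 triggers fragmentation to carbon dioxide, phthalimide anion and the primary C13' radical. The radical is captured at the alkenylnickel species and reductive elimination from the resulting trivalent alkyl(alkenyl)nickel forms the C13'–C14' sp3–sp2 bond, the dissolving Mg anode supplying the electrons. The closest known reaction type is the nickel-electrocatalytic decarboxylative alkenylation of redox-active esters with alkenyl halides, applied here to a new pair of partners. No ring is closed and no stereocentre is created; the only stereochemical element, the C14'=C15' E alkene, is dictated by 14 because oxidative addition and reductive elimination at an alkenyl carbon are stereoretentive. The step needs cross-coupling to outrun homocoupling of 14 and reduction of the radical to the alkane, which is favoured by the excess of the simple iodide, the unhindered primary radical and the thirteen methylenes that keep the radical out of cyclisation range of the ring. The tetramethoxyarene, easy to oxidise but hard to reduce, is a spectator at the cathode, and Mg dissolution holds the anode far below the potential of arene oxidation.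

Step 7
Reactants: 15 1,2,4,5-tetramethoxy-3-[(E)-nonadec-14-enyl]benzene
Product: 16 2,5-dimethoxy-3-[(E)-nonadec-14-enyl]cyclohexa-2,5-diene-1,4-dione
Conditions: (NH4)2Ce(NO3)6 (2.5 equiv), MeCN/H2O, 0 °C
Reagents that add atoms: water, O
Why: In this oxidative demethylation by tetravalent cerium the arene radical cation takes up water at two para methoxy-bearing carbons and loses two methanol, either para pair leading to the same 2,5-dimethoxy-1,4-benzoquinone, while the isolated alkene is not oxidised at this potential.

Step 8
Reactants: 16 2,5-dimethoxy-3-[(E)-nonadec-14-enyl]cyclohexa-2,5-diene-1,4-dione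
Product: 17 2,5-dihydroxy-3-[(E)-nonadec-14-enyl]cyclohexa-2,5-diene-1,4-dione
Conditions: 2 M aq. NaOH, EtOH, 70 °C; then aq. HCl
Reagents that add atoms: sodium hydroxide, [Na+].[OH-]
Why: In this addition–elimination hydrolysis of two vinylogous methyl esters hydroxide adds at the methoxy-bearing carbons and expels methoxide, the stable dianion of the dihydroxyquinone drives the reaction, and acidification should release the target without touching the E alkene.

Compound list
1 | 1,2,4,5-tetramethoxybenzene | COc1cc(OC)c(OC)cc1OC | starting material
2 | 1,12-dibromododecane | BrCCCCCCCCCCCCBr | starting material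
3 | (2,3,5,6-tetramethoxyphenyl)lithium (formed in the flask, not isolated) | COc1cc(OC)c(OC)c([Li])c1OC | intermediate
4 | 3-(12-bromododecyl)-1,2,4,5-tetramethoxybenzene | COc1cc(OC)c(OC)c(CCCCCCCCCCCCBr)c1OC | intermediate
5 | diethyl malonate | CCOC(=O)CC(=O)OCC | starting material
6 | sodium diethyl malonate (enolate, formed in the flask, not isolated) | CCOC(=O)[CH-]C(=O)OCC.[Na+] | intermediate
7 | diethyl 2-[12-(2,3,5,6-tetramethoxyphenyl)dodecyl]propanedioate | CCOC(=O)C(CCCCCCCCCCCCc1c(OC)c(OC)cc(OC)c1OC)C(=O)OCC | intermediate
8 | 2-[12-(2,3,5,6-tetramethoxyphenyl)dodecyl]propanedioic acid (not isolated) | OC(=O)C(CCCCCCCCCCCCc1c(OC)c(OC)cc(OC)c1OC)C(=O)O | intermediate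
9 | 14-(2,3,5,6-tetramethoxyphenyl)tetradecanoic acid | COc1cc(OC)c(OC)c(CCCCCCCCCCCCCC(=O)O)c1OC | intermediate
10 | N-hydroxyphthalimide | ON1C(=O)c2ccccc2C1=O | starting material
11 | 1,3-dioxoisoindolin-2-yl 14-(2,3,5,6-tetramethoxyphenyl)tetradecanoate | COc1cc(OC)c(OC)c(CCCCCCCCCCCCCC(=O)ON2C(=O)c3ccccc3C2=O)c1OC | intermediate
12 | hex-1-yne | C#CCCCC | starting material
13 | chlorobis(cyclopentadienyl)[(E)-hex-1-enyl]zirconium (not isolated) | CCCC/C=C/[Zr+2]Cl.c1cc[cH-]c1.c1cc[cH-]c1 | intermediate
14 | (E)-1-iodohex-1-ene | CCCC/C=C/I | intermediate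
15 | 1,2,4,5-tetramethoxy-3-[(E)-nonadec-14-enyl]benzene | CCCC/C=C/CCCCCCCCCCCCCc1c(OC)c(OC)cc(OC)c1OC | intermediate
16 | 2,5-dimethoxy-3-[(E)-nonadec-14-enyl]cyclohexa-2,5-diene-1,4-dione | CCCC/C=C/CCCCCCCCCCCCCC1=C(OC)C(=O)C=C(OC)C1=O | intermediate
17 | 2,5-dihydroxy-3-[(E)-nonadec-14-enyl]cyclohexa-2,5-diene-1,4-dione | CCCC/C=C/CCCCCCCCCCCCCC1=C(O)C(=O)C=C(O)C1=O | target

Total step count: 8. Longest linear sequence: 7 steps (steps 1, 2, 3, 4, 6, 7 and 8, from 1 to 17); step 5 is a one-step branch.

Steps most likely to fail

Step 6. The electrochemical union may lose out to reduction of the C13' radical to the saturated chain or to homocoupling of the alkenyl iodide. The fallback makes the alkene by olefination instead and sets out from acid 9. LiAlH4 in THF should give 14-(2,3,5,6-tetramethoxyphenyl)tetradecan-1-ol F1, and Dess–Martin periodinane in CH2Cl2 should oxidise it to 14-(2,3,5,6-tetramethoxyphenyl)tetradecanal F2. In parallel, 1-phenyl-1H-tetrazole-5-thiol is S-alkylated with 1-bromopentane (K2CO3, acetone) to 5-(pentylsulfanyl)-1-phenyl-1H-tetrazole F3. Oxidation (H2O2, (NH4)6Mo7O24·4H2O, EtOH) then gives 5-(pentylsulfonyl)-1-phenyl-1H-tetrazole F4. Julia–Kocienski olefination of F2 with the anion of F4 (KN(SiMe3)2, DME, −60 °C to rt) should form C14'=C15' mainly as the E isomer and comes back to the route at 15.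

Step 1. Alkylation of the hindered aryllithium may be spoiled by double arylation of the dibromide, by elimination of HBr or by slow substitution. The fallback forms the aryl–C1' bond by acylation and sets out from 1. Commercial 14-methoxy-14-oxotetradecanoic acid is converted with (COCl)2 and catalytic DMF into methyl 14-chloro-14-oxotetradecanoate F5. Aryllithium 3, made from 1 as in step 1, is transmetalated with ZnCl2 to chloro(2,3,5,6-tetramethoxyphenyl)zinc F6. Negishi acylation with F5 under Pd(PPh3)4 catalysis should give methyl 14-oxo-14-(2,3,5,6-tetramethoxyphenyl)tetradecanoate F7. Ionic hydrogenation (Et3SiH, CF3CO2H) reduces the aryl ketone to methyl 14-(2,3,5,6-tetramethoxyphenyl)tetradecanoate F8, and LiOH in THF/H2O gives acid 9, where the route is rejoined; steps 2 and 3 are then not needed.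

Step 7. Oxidation with tetravalent cerium may go astray through oxidative aryl–aryl dimerisation, ring nitration or over-oxidation. The fallback oxidises the ring electrochemically at the ketal level and sets out from 15. Anodic oxidation at a Pt anode in methanolic KOH at 0 °C should give the quinone bis(dimethyl ketal) 1,3,3,4,6,6-hexamethoxy-2-[(E)-nonadec-14-enyl]cyclohexa-1,4-diene F9. Mild hydrolysis (dilute aqueous HCl in acetone, rt) should unmask both carbonyl groups and comes back to the route at 16.

Further compounds
F1 | step 6 | 14-(2,3,5,6-tetramethoxyphenyl)tetradecan-1-ol | COc1cc(OC)c(OC)c(CCCCCCCCCCCCCCO)c1OC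
F2 | step 6 | 14-(2,3,5,6-tetramethoxyphenyl)tetradecanal | COc1cc(OC)c(OC)c(CCCCCCCCCCCCCC=O)c1OC
F3 | step 6 | 5-(pentylsulfanyl)-1-phenyl-1H-tetrazole | CCCCCSc1nnnn1-c1ccccc1
F4 | step 6 | 5-(pentylsulfonyl)-1-phenyl-1H-tetrazole | CCCCCS(=O)(=O)c1nnnn1-c1ccccc1
F5 | step 1 | methyl 14-chloro-14-oxotetradecanoate | COC(=O)CCCCCCCCCCCCC(=O)Cl
F6 | step 1 | chloro(2,3,5,6-tetramethoxyphenyl)zinc | COc1cc(OC)c(OC)c([Zn]Cl)c1OC
F7 | step 1 | methyl 14-oxo-14-(2,3,5,6-tetramethoxyphenyl)tetradecanoate | COC(=O)CCCCCCCCCCCCC(=O)c1c(OC)c(OC)cc(OC)c1OC
F8 | step 1 | methyl 14-(2,3,5,6-tetramethoxyphenyl)tetradecanoate | COC(=O)CCCCCCCCCCCCCc1c(OC)c(OC)cc(OC)c1OC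
F9 | step 7 | 1,3,3,4,6,6-hexamethoxy-2-[(E)-nonadec-14-enyl]cyclohexa-1,4-diene | CCCC/C=C/CCCCCCCCCCCCCC1=C(OC)C(OC)(OC)C=C(OC)C1(OC)OC
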